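**Retrosynthetic overview**
1. The last C–C bond is a Negishi coupling between the 6-iodochromanyl benzophenone and the primary alkylzinc of the C10 side chain. The side chain comes from (R)-limonene oxide by ring cleavage, Wittig methylenation and photochemical decarboxylative iodination (one carbon lost).
2. The dihydropyran ring closes by acid-mediated attack of the ortho phenol on the tertiary carbinol of a (2R)-2,3-dihydroxy-3-methylbutyl chain; the carbinol comes from MeMgBr addition to a dioxolanone.
3. The key bond, ArC–CH2 of that chain, is made by a photochemical decarboxylative C–H alkylation of the ring A aryloxide with the N-acyloxyphthalimide of D-malic acid acetonide.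
4. The benzophenone core comes from Friedel–Crafts acylation of 3,5-dimethoxyphenol with 3-hydroxybenzoic acid, then demethylation ortho to the ketone.
5. Ring order: rings A and B are bought; the dihydropyran ring is the only ring formed (step 7), before the side chain is attached.

Assumption: (+)-limonene oxide is the commercial cis/trans mixture of the (4R) series, and D-malic acid is bought as the cheap source of the carbinol centre.

**Step 1**
Reactants: 1 3,5-dimethoxyphenol; 2 3-hydroxybenzoic acid
Product: 3 (2-hydroxy-4,6-dimethoxyphenyl)(3-hydroxyphenyl)methanone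
Conditions: Eaton's reagent (P2O5 in MeSO3H), 70 °C
Reagents that add atoms: none
Why: Friedel–Crafts acylation of the activated phenol ortho to OH, where the hydrogen-bonded o-hydroxyketone is the favoured product and any aryl ester formed rearranges (Fries) in the medium.

**Step 2**
Reactants: 3 (2-hydroxy-4,6-dimethoxyphenyl)(3-hydroxyphenyl)methanone
Product: 4 (2,6-dihydroxy-4-methoxyphenyl)(3-hydroxyphenyl)methanone
Conditions: BCl3 (3.5 equiv), CH2Cl2, −78 → 0 °C; aqueous work-up
Reagents that add atoms: none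
Why: Chelation-controlled Lewis-acid demethylation, in which boron bound to the ketone cleaves only the OMe ortho to C=O and leaves the para OMe.

**Step 3**
Reactants: 5 D-malic acid
Product: 6 2-[(4R)-2,2-dimethyl-5-oxo-1,3-dioxolan-4-yl]acetic acid
Conditions: 2,2-dimethoxypropane, p-TsOH·H2O (cat.), 20 °C
Reagents that add atoms: 2,2-dimethoxypropane, COC(C)(C)OC
Why: Acetalisation of the α-hydroxy acid to the five-membered dioxolanone leaves the CH2CO2H arm free and does not touch the stereocentre.

**Step 4**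
Reactants: 6 2-[(4R)-2,2-dimethyl-5-oxo-1,3-dioxolan-4-yl]acetic acid
Product: 7 1,3-dioxoisoindolin-2-yl 2-[(4R)-2,2-dimethyl-5-oxo-1,3-dioxolan-4-yl]acetate
Conditions: N-hydroxyphthalimide, DIC, DMAP (5 mol%), CH2Cl2, 0 → 20 °C
Reagents that add atoms: N-hydroxyphthalimide, ON1C(=O)c2ccccc2C1=O
Why: Carbodiimide (Steglich-type) esterification gives the redox-active ester.

**Step 5**
Reactants: 4 (2,6-dihydroxy-4-methoxyphenyl)(3-hydroxyphenyl)methanone (2 equiv); 7 1,3-dioxoisoindolin-2-yl 2-[(4R)-2,2-dimethyl-5-oxo-1,3-dioxolan-4-yl]acetate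
Product: 8 (5R)-5-{[2,4-dihydroxy-3-(3-hydroxybenzoyl)-6-methoxyphenyl]methyl}-2,2-dimethyl-1,3-dioxolan-4-one
Conditions: 2-tert-butyl-1,1,3,3-tetramethylguanidine (1 equiv per 4), DMA, 405 nm LEDs, 15 °C, Ar; dilute citric acid work-up
Reagents that add atoms: none
Why: Proposed new method: photodecarboxylative C–H alkylation of an aryloxide with a redox-active ester, in which one equivalent of base deprotonates only the more acidic 2,6-dihydroxyaryl ketone ring A (estimated pKa about 8 against about 9 for the ring B phenol), the aryloxide and the electron-poor phthalimide of 7 form an electron donor–acceptor complex whose excitation transfers one electron, the ester radical anion loses phthalimide anion and CO2 to give a primary alkyl radical with no fast rearrangement channel, and that radical couples with the persistent aryloxyl radical (or adds to a second aryloxide and passes the electron to 7 in an SRN1-type chain) at C3, equivalent to C5 by symmetry, before tautomerisation restores the phenol; the closest known reactions are the photostimulated SRN1 C-alkylation of phenoxides and naphthoxides with neopentyl and bridgehead iodides, the donor–acceptor-complex alkylation of phenolates with perfluoroalkyl iodides and α-iodosulfones, and donor–acceptor activation of N-acyloxyphthalimides; the stereocentre is β to the radical and is carried over from D-malic acid.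

**Step 6**
Reactants: 8 (5R)-5-{[2,4-dihydroxy-3-(3-hydroxybenzoyl)-6-methoxyphenyl]methyl}-2,2-dimethyl-1,3-dioxolan-4-one
Product: 10 {3-[(2R)-2,3-dihydroxy-3-methylbutyl]-2,6-dihydroxy-4-methoxyphenyl}(3-hydroxyphenyl)methanone, via methyl ketone 9 (not isolated)
Conditions: MeMgBr (10 equiv), THF, 0 → 20 °C; aqueous NH4Cl
Reagents that add atoms: methylmagnesium bromide, C[Mg]Br
Why: Double Grignard addition to the activated dioxolanone carbonyl (the first addition opens the ring and releases acetone) gives the tertiary carbinol, while the diaryl ketone is shielded as a di-ortho magnesium phenoxide (a vinylogous carboxylate) and the α-alkoxide stereocentre is not enolised.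

**Step 7**
Reactants: 10 {3-[(2R)-2,3-dihydroxy-3-methylbutyl]-2,6-dihydroxy-4-methoxyphenyl}(3-hydroxyphenyl)methanone
Product: 11 [(3R)-3,7-dihydroxy-5-methoxy-2,2-dimethyl-3,4-dihydro-2H-chromen-8-yl](3-hydroxyphenyl)methanone
Conditions: p-TsOH·H2O (20 mol%), 1,2-dichloroethane, 70 °C
Reagents that add atoms: none
Why: SN1 cyclodehydration, in which the tertiary cation is trapped by the only ortho OH to close the six-membered ether; the C3–O bond is never broken, so (R) is retained.

**Step 8**
Reactants: 11 [(3R)-3,7-dihydroxy-5-methoxy-2,2-dimethyl-3,4-dihydro-2H-chromen-8-yl](3-hydroxyphenyl)methanone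
Product: 12 [(3R)-3,7-dihydroxy-6-iodo-5-methoxy-2,2-dimethyl-3,4-dihydro-2H-chromen-8-yl](3-hydroxyphenyl)methanone
Conditions: NIS (1.05 equiv), MeCN, 0 °C
Reagents that add atoms: N-iodosuccinimide, O=C1CCC(=O)N1I
Why: Electrophilic aromatic iodination goes to the single C–H of the trioxygenated ring A, which is far more nucleophilic than ring B.

**Step 9**
Reactants: 13 (+)-limonene oxide (4R; cis/trans mixture)
Product: 15 (3R)-6-oxo-3-(prop-1-en-2-yl)heptanal, via limonene glycol 14 (not isolated)
Conditions: H5IO6 (1.2 equiv), THF/H2O, 0 → 20 °C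
Reagents that add atoms: water, O
Why: Acid-catalysed epoxide hydrolysis followed by periodate (Malaprade) glycol cleavage; both epoxide diastereomers converge and the stereocentre is remote from the bonds that react.

**Step 10**
Reactants: 15 (3R)-6-oxo-3-(prop-1-en-2-yl)heptanal
Product: 16 (3R)-6-oxo-3-(prop-1-en-2-yl)heptanoic acid
Conditions: NaClO2, NaH2PO4, 2-methyl-2-butene (excess), t-BuOH/H2O, 0 → 20 °C
Reagents that add atoms: sodium chlorite, [Na+].[O-]Cl=O
Why: Pinnick oxidation is selective for the aldehyde, and the scavenger keeps hypochlorite away from the isopropenyl group.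

**Step 11**
Reactants: 16 (3R)-6-oxo-3-(prop-1-en-2-yl)heptanoic acid
Product: 17 (3R)-6-methyl-3-(prop-1-en-2-yl)hept-6-enoic acid
Conditions: Ph3PCH3Br (2.5 equiv), KOtBu (3.5 equiv), THF, 0 → 20 °C; then acidify to pH 3
Reagents that add atoms: methyltriphenylphosphonium bromide, C[P+](c1ccccc1)(c1ccccc1)c1ccccc1.[Br-]
Why: Wittig methylenation of the methyl ketone with the carboxylate as an inert spectator; the stereocentre is not α to any carbonyl.

**Step 12**
Reactants: 17 (3R)-6-methyl-3-(prop-1-en-2-yl)hept-6-enoic acid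
Product: 19 (3S)-3-(iodomethyl)-2,6-dimethylhepta-1,6-diene, via Barton ester 18 (not isolated)
Conditions: 1-hydroxypyridine-2(1H)-thione, DIC, CH2Cl2, 0 °C, dark; then CHI3 (2.5 equiv), white LEDs, 20 °C
Reagents that add atoms: iodoform, IC(I)I; 1-hydroxypyridine-2(1H)-thione, ON1C=CC=CC1=S (kept only in 18)
Why: Barton decarboxylative iodination, a radical chain in which iodine-atom transfer from excess iodoform is expected to be much faster than the 3-exo and 5-exo/6-endo ring closures open to this primary radical (estimated 10^4–10^5 s-1); the stereocentre is β to the radical and only its descriptor changes.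

**Step 13**
Reactants: 12 [(3R)-3,7-dihydroxy-6-iodo-5-methoxy-2,2-dimethyl-3,4-dihydro-2H-chromen-8-yl](3-hydroxyphenyl)methanone; 19 (3S)-3-(iodomethyl)-2,6-dimethylhepta-1,6-diene (3 equiv)
Product: 21 [(3R)-3,7-dihydroxy-5-methoxy-2,2-dimethyl-6-[(2R)-5-methyl-2-(prop-1-en-2-yl)hex-5-en-1-yl]-3,4-dihydro-2H-chromen-8-yl](3-hydroxyphenyl)methanone, via alkylzinc iodide 20 (not isolated)
Conditions: 19, Zn dust (activated), LiCl, THF, 40 °C; then slow addition to 12, Pd(OAc)2 (5 mol%), SPhos (10 mol%), THF, 25 → 45 °C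
Reagents that add atoms: zinc, [Zn] (kept only in 20)
Why: Negishi coupling, a two-electron pathway with no free radical to rearrange; zinc insertion keeps the homoallyl/hexenyl skeleton, the SPhos–palladium catalyst is known to couple alkylzincs faster than free phenol and alcohol OH groups protonate them and to handle di-ortho-substituted aryl halides, and the stereocentre β to zinc is untouched.

**Compound list**
1 | 3,5-dimethoxyphenol | COc1cc(O)cc(OC)c1 | starting material
2 | 3-hydroxybenzoic acid | OC(=O)c1cccc(O)c1 | starting material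
3 | (2-hydroxy-4,6-dimethoxyphenyl)(3-hydroxyphenyl)methanone | COc1cc(O)c(C(=O)c2cccc(O)c2)c(OC)c1 | intermediate
4 | (2,6-dihydroxy-4-methoxyphenyl)(3-hydroxyphenyl)methanone | COc1cc(O)c(C(=O)c2cccc(O)c2)c(O)c1 | intermediate
5 | D-malic acid, (2R)-2-hydroxybutanedioic acid | OC(=O)C[C@@H](O)C(=O)O | starting material
6 | 2-[(4R)-2,2-dimethyl-5-oxo-1,3-dioxolan-4-yl]acetic acid | OC(=O)C[C@H]1OC(C)(C)OC1=O | intermediate
7 | 1,3-dioxoisoindolin-2-yl 2-[(4R)-2,2-dimethyl-5-oxo-1,3-dioxolan-4-yl]acetate | O=C(C[C@H]1OC(C)(C)OC1=O)ON1C(=O)c2ccccc2C1=O | intermediate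
8 | (5R)-5-{[2,4-dihydroxy-3-(3-hydroxybenzoyl)-6-methoxyphenyl]methyl}-2,2-dimethyl-1,3-dioxolan-4-one | COc1cc(O)c(C(=O)c2cccc(O)c2)c(O)c1C[C@H]1OC(C)(C)OC1=O | intermediate
9 | (3R)-4-[2,4-dihydroxy-3-(3-hydroxybenzoyl)-6-methoxyphenyl]-3-hydroxybutan-2-one (methyl ketone) | COc1cc(O)c(C(=O)c2cccc(O)c2)c(O)c1C[C@@H](O)C(C)=O | intermediate
10 | {3-[(2R)-2,3-dihydroxy-3-methylbutyl]-2,6-dihydroxy-4-methoxyphenyl}(3-hydroxyphenyl)methanone | COc1cc(O)c(C(=O)c2cccc(O)c2)c(O)c1C[C@@H](O)C(C)(C)O | intermediate
11 | [(3R)-3,7-dihydroxy-5-methoxy-2,2-dimethyl-3,4-dihydro-2H-chromen-8-yl](3-hydroxyphenyl)methanone | COc1cc(O)c(C(=O)c2cccc(O)c2)c2c1C[C@@H](O)C(C)(C)O2 | intermediate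
12 | [(3R)-3,7-dihydroxy-6-iodo-5-methoxy-2,2-dimethyl-3,4-dihydro-2H-chromen-8-yl](3-hydroxyphenyl)methanone | COc1c(I)c(O)c(C(=O)c2cccc(O)c2)c2c1C[C@@H](O)C(C)(C)O2 | intermediate
13 | (+)-limonene oxide, (4R)-1-methyl-4-(prop-1-en-2-yl)-7-oxabicyclo[4.1.0]heptane, cis/trans mixture | CC(=C)[C@@H]1CCC2(C)OC2C1 | starting material
14 | (4R)-1-methyl-4-(prop-1-en-2-yl)cyclohexane-1,2-diol (limonene glycol) | CC(=C)[C@@H]1CCC(C)(O)C(O)C1 | intermediate
15 | (3R)-6-oxo-3-(prop-1-en-2-yl)heptanal | CC(=O)CC[C@H](CC=O)C(C)=C | intermediate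
16 | (3R)-6-oxo-3-(prop-1-en-2-yl)heptanoic acid | CC(=O)CC[C@H](CC(=O)O)C(C)=C | intermediate
17 | (3R)-6-methyl-3-(prop-1-en-2-yl)hept-6-enoic acid | C=C(C)CC[C@H](CC(=O)O)C(C)=C | intermediate
18 | 2-sulfanylidenepyridin-1(2H)-yl (3R)-6-methyl-3-(prop-1-en-2-yl)hept-6-enoate (Barton ester) | C=C(C)CC[C@H](CC(=O)ON1C=CC=CC1=S)C(C)=C | intermediate
19 | (3S)-3-(iodomethyl)-2,6-dimethylhepta-1,6-diene | C=C(C)CC[C@H](CI)C(C)=C | intermediate
20 | iodido[(2S)-5-methyl-2-(prop-1-en-2-yl)hex-5-en-1-yl]zinc (alkylzinc iodide) | C=C(C)CC[C@H](C[Zn]I)C(C)=C | intermediate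
21 | [(3R)-3,7-dihydroxy-5-methoxy-2,2-dimethyl-6-[(2R)-5-methyl-2-(prop-1-en-2-yl)hex-5-en-1-yl]-3,4-dihydro-2H-chromen-8-yl](3-hydroxyphenyl)methanone | C=C(C)CC[C@H](Cc1c(O)c(C(=O)c2cccc(O)c2)c2c(c1OC)C[C@@H](O)C(C)(C)O2)C(=C)C | target

**Totals**
Total steps: 13. Longest linear sequence: 7 (steps 1, 2, 5, 6, 7, 8, 13; the D-malic acid branch through steps 3 and 4 is equally long).

**Steps most likely to fail and their fallbacks**

Step 5 is the new photochemical aryloxide alkylation. It may fail through O-acylation of the aryloxide by the active ester, O- instead of C-coupling, double alkylation, or simply too low a quantum yield. The fallback uses known chemistry: 4 is iodinated with NIS (MeCN, 0 °C) to (2,6-dihydroxy-3-iodo-4-methoxyphenyl)(3-hydroxyphenyl)methanone F1, and F1 is joined to 7 by the nickel-catalysed reductive cross-electrophile coupling of aryl iodides with N-acyloxyphthalimides (NiBr2·DME, 4,4'-di-tert-butyl-2,2'-bipyridine, Zn dust, DMA, 25 °C). It sets out from 4 and comes back to the route at 8.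

Step 13 is a Negishi coupling on a di-ortho-substituted aryl iodide with three free OH groups. Risks are protonolysis of the zinc reagent, protodeiodination and β-hydride elimination. The fallback changes the organometallic: 19 is treated with t-BuLi (Et2O, −78 °C) to give [(2S)-5-methyl-2-(prop-1-en-2-yl)hex-5-en-1-yl]lithium F2, which is trapped with 9-methoxy-9-borabicyclo[3.3.1]nonane as lithium 9-methoxy-9-[(2S)-5-methyl-2-(prop-1-en-2-yl)hex-5-en-1-yl]-9-boranuidabicyclo[3.3.1]nonane F3. F3 is coupled with 12 under aqueous B-alkyl Suzuki–Miyaura conditions (PdCl2(dppf), K3PO4, DMF/H2O, 20 → 50 °C), which tolerate phenoxides. It sets out from 19 and 12 and comes back at 21.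

Step 6 puts MeMgBr on a substrate that carries a diaryl ketone and three acidic OH groups. Risks are an insoluble magnesium phenoxide or addition to the ketone. The fallback installs the two methyl groups before the arene is attached:
- 6 with MeMgBr (4 equiv, THF, 0 °C, acidic work-up) gives (4R)-4-hydroxy-5,5-dimethyloxolan-2-one F4.
- 2,2-Dimethoxypropane, MeOH and p-TsOH (cat.) open F4 to methyl 2-[(4R)-2,2,5,5-tetramethyl-1,3-dioxolan-4-yl]acetate F5.
- LiOH (THF/H2O) gives 2-[(4R)-2,2,5,5-tetramethyl-1,3-dioxolan-4-yl]acetic acid F6.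
- N-hydroxyphthalimide and DIC give 1,3-dioxoisoindolin-2-yl 2-[(4R)-2,2,5,5-tetramethyl-1,3-dioxolan-4-yl]acetate F7.
- F7 is coupled with 4 under the step 5 conditions to give {2,6-dihydroxy-4-methoxy-3-{[(4R)-2,2,5,5-tetramethyl-1,3-dioxolan-4-yl]methyl}phenyl}(3-hydroxyphenyl)methanone F8.
- p-TsOH in aqueous MeOH (20 °C) removes the acetonide.

It sets out from 6 and comes back at 10.

**Further compounds**
F1 | step 5 | (2,6-dihydroxy-3-iodo-4-methoxyphenyl)(3-hydroxyphenyl)methanone | COc1cc(O)c(C(=O)c2cccc(O)c2)c(O)c1I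
F2 | step 13 | [(2S)-5-methyl-2-(prop-1-en-2-yl)hex-5-en-1-yl]lithium | C=C(C)CC[C@H](C[Li])C(C)=C
F3 | step 13 | lithium 9-methoxy-9-[(2S)-5-methyl-2-(prop-1-en-2-yl)hex-5-en-1-yl]-9-boranuidabicyclo[3.3.1]nonane | [Li+].C=C(C)CC[C@H](C[B-]1(OC)C2CCCC1CCC2)C(C)=C
F4 | step 6 | (4R)-4-hydroxy-5,5-dimethyloxolan-2-one | O=C1C[C@@H](O)C(C)(C)O1
F5 | step 6 | methyl 2-[(4R)-2,2,5,5-tetramethyl-1,3-dioxolan-4-yl]acetate | COC(=O)C[C@H]1OC(C)(C)OC1(C)C
F6 | step 6 | 2-[(4R)-2,2,5,5-tetramethyl-1,3-dioxolan-4-yl]acetic acid | OC(=O)C[C@H]1OC(C)(C)OC1(C)C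
F7 | step 6 | 1,3-dioxoisoindolin-2-yl 2-[(4R)-2,2,5,5-tetramethyl-1,3-dioxolan-4-yl]acetate | O=C(C[C@H]1OC(C)(C)OC1(C)C)ON1C(=O)c2ccccc2C1=O
F8 | step 6 | {2,6-dihydroxy-4-methoxy-3-{[(4R)-2,2,5,5-tetramethyl-1,3-dioxolan-4-yl]methyl}phenyl}(3-hydroxyphenyl)methanone | COc1cc(O)c(C(=O)c2cccc(O)c2)c(O)c1C[C@H]1OC(C)(C)OC1(C)C
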